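**Retrosynthetic overview**
1. The target is a trans-(2S,3R)-2-aryl-3-hydroxymethyl-2,3-dihydrobenzofuran: ring A (benzo ring C3a–C7a with 7-OMe and the C5 acrylic acid), ring B (O1, C2, C3, C3a, C7a) and ring C (syringyl on C2).
2. Feature used: C2 of ring B is a single benzylic carbon bonded only to O1, C3, H and ring C, and C3 carries ring A plus one carbon (CH2OH). C2 can therefore arrive as a sulfonium benzylide carbon, and C3 with its CH2 as the alkene carbons of a ring A 2-hydroxy-β-nitrostyrene.
3. Key disconnection: bonds C2–C3 and O1–C2 of ring B, leading back to the bromo-nitrostyrene and a C2-symmetric syringylmethyl thiolanium salt (formal [4+1]). Ring B is the only ring formed; rings A and C are bought.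
4. After ring B: CH2NO2 to CO2H to CH2OH, then Heck coupling at C5–Br with methyl acrylate, then ester and MOM cleavage.
5. Before ring B: Henry condensation on 5-bromo-ortho-vanillin; syringaldehyde to MOM ether, alcohol and bromide; (2R,5R)-hexane-2,5-diol to dimesylate to (2S,5S)-thiolane, then S-benzylation.

Key step: step 8

Remark (assumption): the sense of induction of the thiolanium benzylide is taken from its aldehyde epoxidation, where the (2R,5R)-sulfide is known to lead to (S,S)-stilbene oxide. The same topology gives the opposite CIP letter at C2 here, because ring C outranks C3 whereas the second epoxide carbon outranks phenyl, so the (2S,5S)-sulfide is assumed to deliver 2S.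

**Route**

Step 1
Reactants: 1 5-bromo-2-hydroxy-3-methoxybenzaldehyde; 2 nitromethane
Product: 4 (E)-4-bromo-2-methoxy-6-(2-nitrovinyl)phenol, via nitroaldol adduct 3 (not isolated)
Conditions: MeNO2 (excess), NH4OAc, AcOH, 90 °C
Reagents that add atoms: none
Why: Henry condensation, in which ammonium acetate promotes addition of nitromethane to the aldehyde and dehydration of 3 gives the conjugated, more stable (E)-nitroalkene; no stereocenter is formed.

Step 2
Reactants: 5 syringaldehyde
Product: 6 3,5-dimethoxy-4-(methoxymethoxy)benzaldehyde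
Conditions: MOMCl, iPr2NEt, CH2Cl2, 0 °C → rt
Reagents that add atoms: chloromethyl methyl ether, COCCl
Why: Williamson-type O-alkylation of the acidic phenol by the reactive α-chloro ether should proceed despite the two flanking methoxy groups, and the acetal is stable to all basic, hydride, borane and palladium steps that follow.

Step 3
Reactants: 6 3,5-dimethoxy-4-(methoxymethoxy)benzaldehyde
Product: 7 [3,5-dimethoxy-4-(methoxymethoxy)phenyl]methanol
Conditions: NaBH4, MeOH, 0 °C
Reagents that add atoms: none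
Why: Borohydride reduction of an aromatic aldehyde leaves the acetal and aryl ethers untouched.

Step 4
Reactants: 7 [3,5-dimethoxy-4-(methoxymethoxy)phenyl]methanol
Product: 8 5-(bromomethyl)-1,3-dimethoxy-2-(methoxymethoxy)benzene
Conditions: CBr4, PPh3, CH2Cl2, 0 °C
Reagents that add atoms: carbon tetrabromide, BrC(Br)(Br)Br
Why: Appel bromination displaces the alkoxyphosphonium by bromide under neutral conditions, which avoids the HBr that would cleave the MOM acetal.

Step 5
Reactants: 9 (2R,5R)-hexane-2,5-diol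
Product: 10 (2R,5R)-hexane-2,5-diyl dimethanesulfonate
Conditions: MsCl, Et3N, CH2Cl2, −10 → 0 °C
Reagents that add atoms: methanesulfonyl chloride, CS(=O)(=O)Cl
Why: O-sulfonylation of the secondary alcohols does not touch the C–O stereocenters, so both keep their configuration.

Step 6
Reactants: 10 (2R,5R)-hexane-2,5-diyl dimethanesulfonate
Product: 11 (2S,5S)-2,5-dimethylthiolane
Conditions: Na2S·9H2O, DMSO, rt; distillation
Reagents that add atoms: sodium sulfide, [Na+].[Na+].[S-2]
Why: Double SN2 displacement by sulfide, the second as a 5-exo-tet ring closure, inverts both centers and turns the (2R,5R)-dimesylate into the (2S,5S)-thiolane.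

Step 7
Reactants: 8 5-(bromomethyl)-1,3-dimethoxy-2-(methoxymethoxy)benzene; 11 (2S,5S)-2,5-dimethylthiolane
Product: 12 (2S,5S)-1-[3,5-dimethoxy-4-(methoxymethoxy)benzyl]-2,5-dimethylthiolan-1-ium tetrafluoroborate
Conditions: 11 (1.5 equiv), NaBF4 (2 equiv), CH2Cl2/H2O (1:1), rt, 48 h; trituration with Et2O
Reagents that add atoms: sodium tetrafluoroborate, [Na+].F[B-](F)(F)F
Why: SN2 S-alkylation of the hindered sulfide by the benzylic bromide is driven forward by exchange of bromide for tetrafluoroborate, and because the sulfide is C2-symmetric its two lone pairs are equivalent and a single sulfonium salt should result.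

Step 8
Reactants: 4 (E)-4-bromo-2-methoxy-6-(2-nitrovinyl)phenol; 12 (2S,5S)-1-[3,5-dimethoxy-4-(methoxymethoxy)benzyl]-2,5-dimethylthiolan-1-ium tetrafluoroborate
Product: 15 (2S,3R)-5-bromo-2-[3,5-dimethoxy-4-(methoxymethoxy)phenyl]-7-methoxy-3-(nitromethyl)-2,3-dihydro-1-benzofuran, via sulfonium ylide 13 (not isolated), via phenoxide–sulfonium betaine 14 (not isolated)
Conditions: 12 (1.2 equiv), Cs2CO3 (2.2 equiv), MeCN, −20 → 0 °C; then aq. NH4Cl
Reagents that add atoms: none
Why: Proposed new method: Cs2CO3 converts 4 into its phenoxide and 12 into the semistabilized benzylide 13, whose carbon adds in Michael fashion to the alkene carbon bonded to ring A (bond C2–C3), and after proton exchange the ortho phenoxide of betaine 14 displaces thiolane 11 from C2 (bond O1–C2). The closest known reaction types are the formal [4+1] annulation of sulfonium ylides with 2-hydroxy-β-nitrostyrenes and ortho-quinone methides to trans-2,3-dihydrobenzofurans and the asymmetric aldehyde epoxidation by benzylides of this thiolane, and what goes beyond them is the use of a non-racemic semistabilized benzylide in the nitrostyrene annulation. Ring B closes by 5-exo-tet SN2 attack of O1 on C2 with inversion. C2 is set by the C2-symmetric thiolanium, whose ylide should react in the conformer with ring C turned away from the thiolane and on the face anti to the ring methyl group that is cis to the ylide carbon, followed by the inversion at closure; C3 is set relative to C2 because only the betaine with ring C and the nitromethyl group on opposite sides closes without eclipsing, so that the trans ring results, the more so if the addition is reversible. The step needs O-closure to win over nitronate C- or O-alkylation and over intermolecular benzyl transfer to the phenoxide, which the ortho phenoxide secures as the strongest nucleophile placed for a five-membered transition state, helped by the low temperature and the non-nucleophilic BF4 counter-ion.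

Step 9
Reactants: 15 (2S,3R)-5-bromo-2-[3,5-dimethoxy-4-(methoxymethoxy)phenyl]-7-methoxy-3-(nitromethyl)-2,3-dihydro-1-benzofuran
Product: 16 (2S,3S)-5-bromo-2-[3,5-dimethoxy-4-(methoxymethoxy)phenyl]-7-methoxy-2,3-dihydro-1-benzofuran-3-carboxylic acid
Conditions: NaNO2 (3 equiv), AcOH (10 equiv), DMSO, 35 °C
Reagents that add atoms: sodium nitrite, [Na+].[O-]N=O; water, O
Why: Nitrosative conversion of a primary nitroalkane into a carboxylic acid (nitrolic acid, then nitrile oxide, then hydroxamic acid) runs in a weakly acidic medium that should not enolise C3, so the trans arrangement is kept (the CIP letter at C3 changes only because CO2H outranks C2) and no epimerisable aldehyde is passed through.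

Step 10
Reactants: 16 (2S,3S)-5-bromo-2-[3,5-dimethoxy-4-(methoxymethoxy)phenyl]-7-methoxy-2,3-dihydro-1-benzofuran-3-carboxylic acid
Product: 17 [(2S,3R)-5-bromo-2-[3,5-dimethoxy-4-(methoxymethoxy)phenyl]-7-methoxy-2,3-dihydro-1-benzofuran-3-yl]methanol
Conditions: BH3·THF, THF, 0 °C → rt; MeOH quench
Reagents that add atoms: none
Why: Borane reduces the carboxylic acid chemoselectively through its acyloxyborane under non-basic conditions, so the aryl bromide, the acetal and the C3 stereocenter are not affected.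

Step 11
Reactants: 17 [(2S,3R)-5-bromo-2-[3,5-dimethoxy-4-(methoxymethoxy)phenyl]-7-methoxy-2,3-dihydro-1-benzofuran-3-yl]methanol; 18 methyl acrylate
Product: 19 methyl (E)-3-[(2S,3R)-2-[3,5-dimethoxy-4-(methoxymethoxy)phenyl]-3-(hydroxymethyl)-7-methoxy-2,3-dihydro-1-benzofuran-5-yl]prop-2-enoate
Conditions: Pd(OAc)2 (5 mol %), P(o-tol)3 (15 mol %), Et3N, DMF, 100 °C
Reagents that add atoms: none
Why: Mizoroki–Heck reaction, in which zerovalent palladium inserts into the C5–Br bond and syn-insertion of the acrylate followed by syn β-hydride elimination gives the (E)-cinnamate; the free alcohol and the MOM ether are tolerated.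

Step 12
Reactants: 19 methyl (E)-3-[(2S,3R)-2-[3,5-dimethoxy-4-(methoxymethoxy)phenyl]-3-(hydroxymethyl)-7-methoxy-2,3-dihydro-1-benzofuran-5-yl]prop-2-enoate
Product: 21 (E)-3-[(2S,3R)-2-(4-hydroxy-3,5-dimethoxyphenyl)-3-(hydroxymethyl)-7-methoxy-2,3-dihydro-1-benzofuran-5-yl]prop-2-enoic acid, via MOM-protected cinnamic acid 20 (not isolated)
Conditions: LiOH·H2O, THF/H2O (3:1), rt; then aq. HCl to ca. 2 M, 40 °C
Reagents that add atoms: lithium hydroxide, [Li+].[OH-]
Why: Saponification of the methyl ester takes place while the phenol is still masked (no phenoxide para to C2), and the following acid-catalysed hydrolysis of the MOM acetal through its oxocarbenium ion frees the phenol without involving C2 or C3.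

**Compound list**
1 | 5-bromo-2-hydroxy-3-methoxybenzaldehyde | COc1cc(Br)cc(C=O)c1O | starting material
2 | nitromethane | C[N+](=O)[O-] | starting material
3 | 4-bromo-2-(1-hydroxy-2-nitroethyl)-6-methoxyphenol (nitroaldol adduct, racemic) | COc1cc(Br)cc(C(O)C[N+](=O)[O-])c1O | intermediate (not isolated)
4 | (E)-4-bromo-2-methoxy-6-(2-nitrovinyl)phenol | COc1cc(Br)cc(/C=C/[N+](=O)[O-])c1O | intermediate
5 | syringaldehyde | COc1cc(C=O)cc(OC)c1O | starting material
6 | 3,5-dimethoxy-4-(methoxymethoxy)benzaldehyde | COCOc1c(OC)cc(C=O)cc1OC | intermediate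
7 | [3,5-dimethoxy-4-(methoxymethoxy)phenyl]methanol | COCOc1c(OC)cc(CO)cc1OC | intermediate
8 | 5-(bromomethyl)-1,3-dimethoxy-2-(methoxymethoxy)benzene | COCOc1c(OC)cc(CBr)cc1OC | intermediate
9 | (2R,5R)-hexane-2,5-diol | C[C@@H](O)CC[C@@H](C)O | starting material
10 | (2R,5R)-hexane-2,5-diyl dimethanesulfonate | C[C@@H](OS(C)(=O)=O)CC[C@@H](C)OS(C)(=O)=O | intermediate
11 | (2S,5S)-2,5-dimethylthiolane | C[C@H]1CC[C@H](C)S1 | intermediate
12 | (2S,5S)-1-[3,5-dimethoxy-4-(methoxymethoxy)benzyl]-2,5-dimethylthiolan-1-ium tetrafluoroborate | C[C@H]1CC[C@H](C)[S+]1Cc1cc(OC)c(OCOC)c(OC)c1.F[B-](F)(F)F | intermediate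
13 | (2S,5S)-2,5-dimethylthiolanium [3,5-dimethoxy-4-(methoxymethoxy)phenyl]methylide | C[C@H]1CC[C@H](C)[S+]1[CH-]c1cc(OC)c(OCOC)c(OC)c1 | intermediate (not isolated)
14 | Michael adduct betaine: ring A phenoxide, C3 bearing CH2NO2 (nitronate shown C-protonated), C2 bearing ring C and the (2S,5S)-thiolanium | [O-]c1c(OC)cc(Br)cc1[C@H](C[N+](=O)[O-])[C@H](c1cc(OC)c(OCOC)c(OC)c1)[S+]1[C@@H](C)CC[C@@H]1C | intermediate (not isolated)
15 | (2S,3R)-5-bromo-2-[3,5-dimethoxy-4-(methoxymethoxy)phenyl]-7-methoxy-3-(nitromethyl)-2,3-dihydro-1-benzofuran (trans) | COc1cc([C@H]2Oc3c(OC)cc(Br)cc3[C@@H]2C[N+](=O)[O-])cc(OC)c1OCOC | intermediate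
16 | (2S,3S)-5-bromo-2-[3,5-dimethoxy-4-(methoxymethoxy)phenyl]-7-methoxy-2,3-dihydro-1-benzofuran-3-carboxylic acid (trans) | COc1cc([C@H]2Oc3c(OC)cc(Br)cc3[C@@H]2C(=O)O)cc(OC)c1OCOC | intermediate
17 | [(2S,3R)-5-bromo-2-[3,5-dimethoxy-4-(methoxymethoxy)phenyl]-7-methoxy-2,3-dihydro-1-benzofuran-3-yl]methanol (trans) | COc1cc([C@H]2Oc3c(OC)cc(Br)cc3[C@@H]2CO)cc(OC)c1OCOC | intermediate
18 | methyl acrylate | C=CC(=O)OC | starting material
19 | methyl (E)-3-[(2S,3R)-2-[3,5-dimethoxy-4-(methoxymethoxy)phenyl]-3-(hydroxymethyl)-7-methoxy-2,3-dihydro-1-benzofuran-5-yl]prop-2-enoate | COc1cc([C@H]2Oc3c(OC)cc(/C=C/C(=O)OC)cc3[C@@H]2CO)cc(OC)c1OCOC | intermediate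
20 | (E)-3-[(2S,3R)-2-[3,5-dimethoxy-4-(methoxymethoxy)phenyl]-3-(hydroxymethyl)-7-methoxy-2,3-dihydro-1-benzofuran-5-yl]prop-2-enoic acid | COc1cc([C@H]2Oc3c(OC)cc(/C=C/C(=O)O)cc3[C@@H]2CO)cc(OC)c1OCOC | intermediate (not isolated)
21 | (E)-3-[(2S,3R)-2-(4-hydroxy-3,5-dimethoxyphenyl)-3-(hydroxymethyl)-7-methoxy-2,3-dihydro-1-benzofuran-5-yl]prop-2-enoic acid | COc1cc([C@H]2Oc3c(OC)cc(/C=C/C(=O)O)cc3[C@@H]2CO)cc(OC)c1O | target

**Step count**
Total: 12 steps. Longest linear sequence: 9 steps (from 5 through steps 2, 3, 4, 7, 8, 9, 10, 11, 12).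

**Steps most likely to fail**

1. Step 8 (bears the label). The benzyl group may be transferred from sulfur to the phenoxide oxygen before the ylide forms, the betaine may close through the nitronate (nitrocyclopropane or isoxazoline N-oxide) instead of through O1, or the ylide may add with poor facial selectivity or give cis/trans mixtures. The fallback uses known chemistry and closes ring B by enantioselective carbenoid C–H insertion instead of ylide annulation; it sets out from 4 and 8 and comes back at 17.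
   - Phenol 4 is O-alkylated with bromide 8 (K2CO3, DMF, rt) to (E)-5-bromo-2-{[3,5-dimethoxy-4-(methoxymethoxy)benzyl]oxy}-1-methoxy-3-(2-nitrovinyl)benzene F1.
   - NaBH4 (THF/MeOH, 0 °C) reduces the nitroalkene to 5-bromo-2-{[3,5-dimethoxy-4-(methoxymethoxy)benzyl]oxy}-1-methoxy-3-(2-nitroethyl)benzene F2.
   - NaNO2/AcOH/DMSO (35 °C) converts this into 2-(5-bromo-2-{[3,5-dimethoxy-4-(methoxymethoxy)benzyl]oxy}-3-methoxyphenyl)acetic acid F3.
   - MeI/K2CO3 (DMF) gives methyl 2-(5-bromo-2-{[3,5-dimethoxy-4-(methoxymethoxy)benzyl]oxy}-3-methoxyphenyl)acetate F4.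
   - Diazo transfer with 4-acetamidobenzenesulfonyl azide and DBU (MeCN) gives methyl 2-(5-bromo-2-{[3,5-dimethoxy-4-(methoxymethoxy)benzyl]oxy}-3-methoxyphenyl)-2-diazoacetate F5.
   - Dirhodium tetrakis[N-phthaloyl-(S)-tert-leucinate], Rh2(S-PTTL)4, or its enantiomer, whichever gives 2S (toluene, −60 °C), should insert the carbenoid into the benzylic ether C–H bond. This gives methyl (2S,3R)-5-bromo-2-[3,5-dimethoxy-4-(methoxymethoxy)phenyl]-7-methoxy-2,3-dihydro-1-benzofuran-3-carboxylate F6 (cis).
   - NaOMe/MeOH epimerises C3 to methyl (2S,3S)-5-bromo-2-[3,5-dimethoxy-4-(methoxymethoxy)phenyl]-7-methoxy-2,3-dihydro-1-benzofuran-3-carboxylate F7 (trans).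
   - LiBH4 (THF, rt) reduces the ester to 17.

2. Step 9. The nitrosation sequence may stall at the nitrolic acid, the nitrile oxide may dimerise, or the electron-rich rings may be C-nitrosated. The fallback sets out from 15 and comes back at 17, bypassing 16. The sodium nitronate of 15 (NaOMe, MeOH, 0 °C) is added to aqueous TiCl3 buffered with NH4OAc (reductive Nef reaction, pH about 5). The crude (2S,3S)-5-bromo-2-[3,5-dimethoxy-4-(methoxymethoxy)phenyl]-7-methoxy-2,3-dihydro-1-benzofuran-3-carbaldehyde F8 is reduced at once with NaBH4 (MeOH, −20 °C) to 17, so that the epimerisable aldehyde is not stored or exposed to base.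

3. Step 12. In aqueous acid the C2–O1 bond, benzylic to the oxygenated ring C, may ionise and erode the trans purity or open ring B before the hindered acetal is hydrolysed. The fallback sets out from 19 and comes back at 21, and removes the MOM group first by silyl transfer instead of protic hydrolysis. TMSOTf and 2,2'-bipyridyl (CH2Cl2, 0 °C, then water) should give methyl (E)-3-[(2S,3R)-2-(4-hydroxy-3,5-dimethoxyphenyl)-3-(hydroxymethyl)-7-methoxy-2,3-dihydro-1-benzofuran-5-yl]prop-2-enoate F9. This is saponified with LiOH (THF/H2O, rt) and acidified cold to pH 3 to give 21.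

**Further compounds**
F1 | step 8 | (E)-5-bromo-2-{[3,5-dimethoxy-4-(methoxymethoxy)benzyl]oxy}-1-methoxy-3-(2-nitrovinyl)benzene | COc1cc(Br)cc(/C=C/[N+](=O)[O-])c1OCc1cc(OC)c(OCOC)c(OC)c1
F2 | step 8 | 5-bromo-2-{[3,5-dimethoxy-4-(methoxymethoxy)benzyl]oxy}-1-methoxy-3-(2-nitroethyl)benzene | COc1cc(Br)cc(CC[N+](=O)[O-])c1OCc1cc(OC)c(OCOC)c(OC)c1
F3 | step 8 | 2-(5-bromo-2-{[3,5-dimethoxy-4-(methoxymethoxy)benzyl]oxy}-3-methoxyphenyl)acetic acid | COc1cc(Br)cc(CC(=O)O)c1OCc1cc(OC)c(OCOC)c(OC)c1
F4 | step 8 | methyl 2-(5-bromo-2-{[3,5-dimethoxy-4-(methoxymethoxy)benzyl]oxy}-3-methoxyphenyl)acetate | COC(=O)Cc1cc(Br)cc(OC)c1OCc1cc(OC)c(OCOC)c(OC)c1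
F5 | step 8 | methyl 2-(5-bromo-2-{[3,5-dimethoxy-4-(methoxymethoxy)benzyl]oxy}-3-methoxyphenyl)-2-diazoacetate | COC(=O)C(=[N+]=[N-])c1cc(Br)cc(OC)c1OCc1cc(OC)c(OCOC)c(OC)c1
F6 | step 8 | methyl (2S,3R)-5-bromo-2-[3,5-dimethoxy-4-(methoxymethoxy)phenyl]-7-methoxy-2,3-dihydro-1-benzofuran-3-carboxylate (cis) | COc1cc([C@H]2Oc3c(OC)cc(Br)cc3[C@H]2C(=O)OC)cc(OC)c1OCOC
F7 | step 8 | methyl (2S,3S)-5-bromo-2-[3,5-dimethoxy-4-(methoxymethoxy)phenyl]-7-methoxy-2,3-dihydro-1-benzofuran-3-carboxylate (trans) | COc1cc([C@H]2Oc3c(OC)cc(Br)cc3[C@@H]2C(=O)OC)cc(OC)c1OCOC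
F8 | step 9 | (2S,3S)-5-bromo-2-[3,5-dimethoxy-4-(methoxymethoxy)phenyl]-7-methoxy-2,3-dihydro-1-benzofuran-3-carbaldehyde | COc1cc([C@H]2Oc3c(OC)cc(Br)cc3[C@@H]2C=O)cc(OC)c1OCOC
F9 | step 12 | methyl (E)-3-[(2S,3R)-2-(4-hydroxy-3,5-dimethoxyphenyl)-3-(hydroxymethyl)-7-methoxy-2,3-dihydro-1-benzofuran-5-yl]prop-2-enoate | COc1cc([C@H]2Oc3c(OC)cc(/C=C/C(=O)OC)cc3[C@@H]2CO)cc(OC)c1O
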